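The ratio of substrate to catalyst charged climbs from 10.0 in the green run to 14.3 in the red run and 20.0 in the flask.

all flasks: gas phase 200 mM (held); catalyst 70 mM

| flask | substrate | remark | time |
|---|---|---|---|
| green | 0.70 M | run made earlier |  |
| red | 1 M | run made earlier |  |
| flask | 1.4 M |  | 15 h |

- green (time / h: target / %, substrate / %): 4.00: 24.6, 48.1; 8.00: 36.3, 22.6; 12.0: 38.3, 11.0; 15.0: 36.9, 6.0
- red (time / h: target / %, substrate / %): 4.00: 21.6, 45.1; 8.00: 31.5, 21.2; 12.0: 32.9, 10.4; 15.0: 31.2, 5.8

(each reading ± 0.3 percentage points)

- at the start none of the gas phase is in solution

- oak: doubling the amount of catalyst, all else as stated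
- birch: doubling the saturation concentration of gas phase, all else as stated
- larch: doubling the transfer coefficient of the gas phase, all else as stated

1. target at 15 h, in percent of the substrate charged
2. the change that raises the amount of target at 15 h, in percent of the substrate charged most ("none" if none brings more than 2 percentage points) (oak / birch / larch / none)
3. amount of target at 15 h, in percent of the substrate charged, after oak

The two runs look contradictory: at 15 h the red run keeps 5.8% of its substrate and the green run 6.0%, yet target stands at 31.2% against 36.9%. Counting turnovers (the turnover number), taken here as the target standing per catalyst, which is the target fraction times the ratio, clears this up. At that time the green run reads 3.69 turnovers and the red run 4.46, so the red run holds more target per catalyst than the green run. Its fraction is lower because the ratio grew by 1.43 and the turnovers by 1.21.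

The logarithm of the second factor over that of the first reads 0.530, with the scatter of the readings behind it. This is the turnover exponent, for catalyst, gas and time as in these runs. Assuming that it holds up to the flask, my own reckoning gives 5.33 turnovers, a target fraction of 26.6%. The forecast gives 25.8%, names birch as the best change and expects 18% after oak, noting that “Target yield, however, drops with loading”.

The flask gives 26.8%, with birch the best change and 31.7% after oak. At 15.0 h the flask holds 48.1% of the substrate charged as self-condensation product. Its 5.36 turnovers, set against the red run, give an exponent of 0.548, where the two runs gave 0.530.

    gas phase ⇌ dissolved gas, rate k1*(csat - [dissolved gas]) (kL = 0.952 h⁻¹)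
    substrate + dissolved gas + catalyst → catalyst + target (k = 13.4 M⁻² h⁻¹)
    target ⇌ isomer of the product (K = 3.50, k = 0.0694 h⁻¹)
    2 substrate → self-condensation product (k = 0.0777 M⁻¹ h⁻¹)

For the neighbour charged with 2.4 M of substrate, the exponent gives 7.09 turnovers, a target fraction of 20.7%. The computed neighbour gives 19.3%.

The data are simulated with made-up constants; the scatter is artificial.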